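Late in the runs the target stood well short of the charge: at 69 min it was 60.3% of the starting material charged in the blue flask, 52.4% in the ochre flask and 72.8% in the violet flask.

| flask | starting material | partner | time |
|---|---|---|---|
| blue | 0.150 M | 0.300 M |  |
| violet | 0.0600 M | 0.210 M |  |
| ochre | 0.220 M | 0.300 M |  |
| grey | 0.150 M | 1.20 M | 69 min |

| run | time / min | [target] / M |
|---|---|---|
| blue run | 2.8 | 0.0156 |
| blue run | 6.2 | 0.0270 |
| blue run | 14 | 0.0428 |
| blue run | 31 | 0.0717 |
| blue run | 69 | 0.0904 |
| violet run | 2.8 | 0.0040 |
| violet run | 6.2 | 0.0085 |
| violet run | 14 | 0.0156 |
| violet run | 31 | 0.0242 |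
| violet run | 69 | 0.0437 |
| ochre run | 2.8 | 0.0175 |
| ochre run | 6.2 | 0.0383 |
| ochre run | 14 | 0.0619 |
| ochre run | 31 | 0.0906 |
| ochre run | 69 | 0.1153 |

(standard deviation of a reading: 0.002 M)

- Overall: starting material + partner -> target.
- Constant volume, constant temperature.
- The analysis sees a species whether free or bound.
- An order is taken over about fifteen percent of the charge, up and down.

- how the opening rate goes with [starting material] round the charge of the blue run: the exponent of the rate at two percent of starting material gone to target (one fixed amount of target, the same in the runs compared)
- how the opening rate goes with [partner] round the charge of the blue run: the exponent of the rate at two percent of starting material gone to target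
- target in the grey run at 69 min, as a share of the starting material charged

I read each run through two quantities:

opening clock τ = charged c_starting material × t / c_target, at the 6.2 min reading (a pseudo-first-order lifetime)

miss ratio B = (charged c_starting material − c_target) / c_target, at 69 min

First I turned the starting material. By hand, a step first order in it, at one constant c_partner, leaves τ and B unmoved. From blue to ochre, τ went from 34.4 min to 35.6 min, which I read as an order of 0.913. But B rose from 0.659 to 0.908, so I supposed a late loss that quickens with c_starting material:

B = g × charged c_starting material × τ

Blue gave g = 0.128 L mol⁻¹ min⁻¹, the loss constant, the miss ratio per unit of charge and of opening clock; ochre read 0.116 L mol⁻¹ min⁻¹ and violet 0.142 L mol⁻¹ min⁻¹.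

Then I turned the partner. By hand, more partner shortens τ, and so lowers B. Violet, with less partner and less starting material, read a longer τ than blue, 43.8 min. Taking the order in starting material as one, that gives a partner order of 0.671, on a reading with 23.5% scatter. For the grey flask I reckoned:

τ = 34.4 min × (0.300 M / 1.20 M)^0.671 = 13.6 min

B = 0.128 L mol⁻¹ min⁻¹ × 0.150 M × 13.6 min = 0.260

share of target = 1 / (1 + B) = 79.4%

The forecast gave orders of 0.8 and 1.6 and a grey share of 90%, more than my figure, holding that “the target seems to inhibit”.

The flask gave orders of 1.0 and 0.65, and a grey share of 80.0%.

    starting material + partner → target (0.2862 L mol⁻¹ min⁻¹)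
    2 starting material → homo dimer (0.1398 L mol⁻¹ min⁻¹)
    2 partner ⇌ idle reagent dimer, settled at all times (5.680 L mol⁻¹)

The quarter times of the blue and ochre flasks were 10.2 min and 11.5 min. The grey miss ratio was 0.250, and divided by 0.128 L mol⁻¹ min⁻¹ and the grey charge of 0.150 M it gives an opening clock of 13.0 min.

The readings were computed with made-up constants; the scatter is artificial.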